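**Plan**

- Ring A carbons are called a1 (chain-bearing), a2, a3, a4, a5, a6 in ring order; a4 and a5 are the A/B fusion carbons. The retrosynthesis removes the glycerol acetonide, cuts the a1–chain bond (enol triflate + C8 alkylborane), traces the a1 ketone to a trans-a1,a2-diol, opens the bond shared by rings C and D (4π) and the ring-B bond opposite a4–a5 (6π), and last cuts the a5–a6 and a4–a3 bonds.
- Enabling feature: a4, a5 and the six other carbons of cyclobutanes B, C and D form one eight-membered loop (cyclooctatetraene). The remaining ring-A carbons a6–a1–a2–a3 are a four-carbon chain spanning the adjacent loop carbons a5 and a4 (the L-threitol chain, its oxygens on a1 and a2).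
- Forward: ring A closes first on the cyclooctatetraene dianion, ring B by thermal 6π closure, rings C and D together by photochemical 4π closure. The cyclobutene is then reduced, the diol trimmed to the a1 ketone, the preassembled C8–glycerol chain coupled at a1, and the ring alkene hydrogenated.
- Stereochemistry: L-threitol is the only source of chirality, and its C2 axis makes the cis-fused bicycle a single enantiomer. Both electrocyclisations go anti (exo); hydride opens the cyclic sulfate at a2 so that oxygen stays on a1; hydrogenation from the convex face of ring A sets a1.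

Key step: step 3

Remark: "convex face" of ring A is the face carrying the a4 and a5 hydrogens and "concave face" the one on which ring B lies; triene 7 and its tautomer 8 are assumed to interconvert only on warming, so that 8 can be handled at or below 0 °C.

**Route**

Step 1
Reactants: 1 1,4-di-O-tosyl-2,3-O-isopropylidene-L-threitol
Product: 3 1,4-dibromo-1,4-dideoxy-2,3-O-isopropylidene-L-threitol, via bromo tosylate 2 (not isolated)
Conditions: LiBr, DMF, 70 °C
Reagents that add atoms: lithium bromide, [Li+].[Br-]
Why: Twofold Finkelstein-type SN2 displacement of the primary sulfonates by bromide; the two dioxolane stereocentres are not at the reacting carbons and are carried over unchanged.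

Step 2
Reactants: 4 cyclooctatetraene
Product: 5 dipotassium cyclooctatetraenide (K2C8H8; THF solution used directly)
Conditions: K (2.1 equiv), THF, rt
Reagents that add atoms: potassium, [K]
Why: Dissolving-metal two-electron reduction turns the tub-shaped 8π polyene into the planar aromatic 10π dianion, the standard preparation of this nucleophile.

Step 3
Reactants: 5 dipotassium cyclooctatetraenide; 3 1,4-dibromo-1,4-dideoxy-2,3-O-isopropylidene-L-threitol
Product: 7 (10S,11S)-10,11-O-isopropylidene-cis-bicyclo[6.4.0]dodeca-2,4,6-triene-10,11-diol (ring A cis-fused to an all-Z cycloocta-1,3,5-triene; acetonide oxygens trans), via tethered potassium cyclooctatrienide 6 (not isolated)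
Conditions: 3 added slowly to 5, THF (dilute), −78 °C → 0 °C; aq. NH4Cl
Reagents that add atoms: none
Why: The aromatic 10π dianion displaces the first primary bromide by SN2 (an electron-transfer/radical-coupling path would form the same bond) to give cyclooctatrienide 6, whose charge lies largely on the ring carbons flanking the new sp3 carbon, and one of these then displaces the second bromide. The closest known reaction type is the double alkylation of the cyclooctatetraene dianion with 1,n-dibromoalkanes to cis-bicyclo[6.n.0]trienes, and the same threitol skeleton is known to bis-alkylate cyclopentadienide. Ring A closes in a 6-exo-tet mode through a chair-like transition state. The two new stereocentres a4 and a5 come out cis because the tether, held on one face at the first alkylated carbon, can reach the neighbouring carbon only from that same face; their absolute sense needs no control, since the dielectrophile is C2-symmetric and closure at either flanking carbon gives the identical bicycle. The step needs vicinal rather than transannular closure, intra- rather than intermolecular second alkylation, and substitution rather than reductive loss of bromide; the four-carbon tether, slow addition of 3 to excess dianion under dilution at low temperature, and the primary bromides are meant to secure these.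

Step 4
Reactants: 7 cis-bicyclo[6.4.0]dodecatriene acetonide
Product: 8 tricyclo[6.4.0.0^2,7]dodeca-3,5-diene-10,11-diol acetonide (ring A and the cyclohexadiene anti across cyclobutane B; both fusions cis)
Conditions: PhMe (degassed), 70 °C, dark; AgNO3–SiO2 chromatography at 0 °C, recovered 7 recycled
Reagents that add atoms: none
Why: Thermal disrotatory 6π electrocyclisation (the cycloocta-1,3,5-triene/bicyclo[4.2.0]octa-2,4-diene valence tautomerism) closes ring B; disrotation makes the two new stereocentres cis, and because the closure is reversible the material should collect in the tautomer with ring A exo on the cyclobutane (anti to the cyclohexadiene), the endo alternative being far more strained.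

Step 5
Reactants: 8 tricyclic diene acetonide
Product: 9 tetracyclo[6.4.0.0^2,7.0^3,6]dodec-4-ene-10,11-diol acetonide (ladderene; ring D a cyclobutene; ring B anti to ring D across ring C)
Conditions: hν (254 nm, quartz), pentane, −20 °C
Reagents that add atoms: none
Why: Photochemical disrotatory 4π electrocyclisation of a cyclohexa-1,3-diene to a bicyclo[2.2.0]hex-2-ene forms the bond shared by rings C and D; the two new stereocentres are cis by geometric necessity, the etheno bridge should fold to the diene face remote from ring B (anti ladder), the low temperature keeps 8 from reverting to 7, and the product no longer absorbs the light.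

Step 6
Reactants: 9 ladderene acetonide
Product: 10 tetracyclo[6.4.0.0^2,7.0^3,6]dodecane-10,11-diol acetonide (saturated ladderane)
Conditions: 2-O2NC6H4SO2NHNH2, Et3N, CH2Cl2, rt
Reagents that add atoms: none
Why: Diimide reduction transfers two hydrogens suprafacially to the strained cyclobutene without a metal catalyst, so neither cyclobutane hydrogenolysis nor acetal loss is expected and no stereocentre is created.

Step 7
Reactants: 10 ladderane acetonide
Product: 11 trans-a1,a2-diol of the ladderane (a1-OH on the convex face; a2-OH on the concave face)
Conditions: 1 M HCl, THF, rt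
Reagents that add atoms: none
Why: Acid-catalysed acetal hydrolysis removes the strained trans-fused dioxolane readily; the C–O bonds of the carbinol carbons are not broken, so their configuration is retained.

Step 8
Reactants: 11 trans-a1,a2-diol
Product: 13 cyclic sulfate of diol 11, via cyclic sulfite 12 (not isolated)
Conditions: SOCl2, Et3N, CH2Cl2, 0 °C; then RuCl3·xH2O (cat.), NaIO4, MeCN/CH2Cl2/H2O, 0 °C
Reagents that add atoms: thionyl chloride, O=S(Cl)Cl; sodium periodate, [Na+].[O-]I(=O)(=O)=O
Why: The standard two-stage cyclic sulfate preparation (cyclic sulfite formation, then RuO4-catalysed oxidation at sulfur) activates both carbinol carbons without touching their configuration.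

Step 9
Reactants: 13 cyclic sulfate
Product: 15 ladderan-a1-ol (hydroxyl on a1 on the convex face; a2 now CH2), via lithium alkyl sulfate 14 (not isolated)
Conditions: LiEt3BH, THF, 0 °C → rt; then H2SO4 (cat.), H2O, THF, rt
Reagents that add atoms: none
Why: SN2 hydride opening of a cyclic sulfate followed by hydrolysis of the sulfate monoester; the trans-fused sulfate locks ring A in the chair with both C–O bonds equatorial and the a5–ring B bond axial, so hydride should enter axially at a2 (past axial hydrogens on a4 and a6) and not at a1 (blocked by the axial a5–ring B bond), the a1–O bond is never broken, and any alcohol from attack at a1 is a diastereomer of 15 that is removed by chromatography, so a regiochemical leak would cost material but not enantiopurity.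

Step 10
Reactants: 15 ladderan-a1-ol
Product: 16 ladderan-a1-one
Conditions: Dess–Martin periodinane, CH2Cl2, rt
Reagents that add atoms: none
Why: Dess–Martin oxidation of a secondary alcohol under neutral conditions; the carbinol stereocentre is given up on purpose, the absolute configuration now residing in the carbonyl being on a1 and not on a2.

Step 11
Reactants: 16 ladderan-a1-one
Product: 18 a1-enol triflate with the a1=a2 double bond, via potassium enolate 17 (not isolated)
Conditions: KN(SiMe3)2, THF, −78 °C; then PhNTf2, −78 → 0 °C
Reagents that add atoms: N-phenylbis(trifluoromethanesulfonimide), O=S(=O)(N(c1ccccc1)S(=O)(=O)C(F)(F)F)C(F)(F)F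
Why: Kinetic enolate formation with a hindered amide base and O-sulfonylation (enol triflate synthesis), expected on the less encumbered a2 side; deprotonation on the a6 side would lead after steps 13 and 14 to the same compound 25, so the site of enolisation is not critical.

Step 12
Reactants: 19 8-bromooct-1-ene; 20 2,2-dimethyl-1,3-dioxan-5-ol
Product: 22 2,2-dimethyl-5-(oct-7-en-1-yloxy)-1,3-dioxane, via sodium alkoxide 21 (not isolated)
Conditions: NaH, DMF, 0 °C → rt
Reagents that add atoms: none
Why: Williamson ether synthesis between a secondary alkoxide and an unhindered primary bromide.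

Step 13
Reactants: 18 a1-enol triflate; 22 2,2-dimethyl-5-(oct-7-en-1-yloxy)-1,3-dioxane
Product: 24 5-{[8-(ladder-a1-en-a1-yl)octyl]oxy}-2,2-dimethyl-1,3-dioxane (a1=a2 alkene), via B-alkyl-9-BBN 23 (not isolated)
Conditions: 22, 9-BBN, THF, rt; then 18, Pd(dppf)Cl2 (cat.), K3PO4 (aq.), DMF, 40 °C
Reagents that add atoms: none
Why: Anti-Markovnikov hydroboration of the terminal alkene followed by B-alkyl Suzuki–Miyaura coupling (oxidative addition of the alkenyl triflate to zerovalent palladium, base-assisted transmetalation, reductive elimination) forms the a1–chain bond at a temperature the ladderane tolerates.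

Step 14
Reactants: 24 coupled ring-A alkene
Product: 25 5-{[8-(ladderan-a1-yl)octyl]oxy}-2,2-dimethyl-1,3-dioxane (chain on the concave face of ring A; cis to ring B)
Conditions: H2 (1 atm), [Ir(cod)(PCy3)(py)]PF6 (cat.), CH2Cl2, rt
Reagents that add atoms: none
Why: Homogeneous catalytic hydrogenation of the trisubstituted alkene should deliver both hydrogens to the convex face of ring A, because the concave face is shielded by the pseudo-axial bond to ring B at a4 or a5; the chain is thereby placed cis to ring B, which is the a1 configuration of the target.

Step 15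
Reactants: 25 saturated acetonide
Product: 26 2-O-[8-(ladderan-a1-yl)octyl]glycerol (target)
Conditions: 1 M HCl, THF, rt
Reagents that add atoms: none
Why: Acid hydrolysis of the 1,3-dioxane acetonide liberates the glycerol 1,3-diol; dilute acid at room temperature should leave the dialkyl ether and the cyclobutanes intact.

**Compound list**

"Ladderane" below means the tetracyclo[6.4.0.0^2,7.0^3,6]dodecane skeleton with all ring fusions cis, ring A anti to ring C and ring B anti to ring D.

1 | 1,4-di-O-tosyl-2,3-O-isopropylidene-L-threitol, (4S,5S) | Cc1ccc(cc1)S(=O)(=O)OC[C@@H]1OC(C)(C)O[C@H]1COS(=O)(=O)c1ccc(C)cc1 | starting material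
2 | 1-bromo-1-deoxy-2,3-O-isopropylidene-4-O-tosyl-L-threitol | BrC[C@@H]1OC(C)(C)O[C@H]1COS(=O)(=O)c1ccc(C)cc1 | intermediate
3 | 1,4-dibromo-1,4-dideoxy-2,3-O-isopropylidene-L-threitol, (4R,5R)-4,5-bis(bromomethyl)-2,2-dimethyl-1,3-dioxolane | BrC[C@@H]1OC(C)(C)O[C@H]1CBr | intermediate
4 | cyclooctatetraene | C1=CC=CC=CC=C1 | starting material
5 | dipotassium cyclooctatetraenide | [K+].[K+].[CH-]1C=CC=C[CH-]C=C1 | intermediate
6 | potassium cyclooctatrienide carrying the (bromomethyl)dioxolanylmethyl tether on its sp3 carbon (threitol configuration retained) | [K+].BrC[C@@H]1OC(C)(C)O[C@H]1CC2C=CC=CC=C[CH-]2 | intermediate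
7 | (10S,11S)-10,11-O-isopropylidene-cis-bicyclo[6.4.0]dodeca-2,4,6-triene-10,11-diol | CC1(C)O[C@H]2C[C@@H]3/C=C\C=C/C=C\[C@@H]3C[C@@H]2O1 | intermediate
8 | tricyclo[6.4.0.0^2,7]dodeca-3,5-diene-10,11-diol acetonide, ring A anti to the cyclohexadiene | CC1(C)O[C@H]2C[C@@H]3[C@H]4C=CC=C[C@H]4[C@@H]3C[C@@H]2O1 | intermediate
9 | tetracyclo[6.4.0.0^2,7.0^3,6]dodec-4-ene-10,11-diol acetonide (ladderene) | CC1(C)O[C@H]2C[C@@H]3[C@H]4[C@@H]5C=C[C@@H]5[C@H]4[C@@H]3C[C@@H]2O1 | intermediate
10 | ladderane trans-a1,a2-diol acetonide | CC1(C)O[C@H]2C[C@@H]3[C@H]4[C@@H]5CC[C@@H]5[C@H]4[C@@H]3C[C@@H]2O1 | intermediate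
11 | ladderane trans-a1,a2-diol, (S,S) carbinol carbons | O[C@H]1C[C@@H]2[C@H]3[C@@H]4CC[C@@H]4[C@H]3[C@@H]2C[C@@H]1O | intermediate
12 | cyclic sulfite of 11 (either configuration at sulfur) | O=S1O[C@H]2C[C@@H]3[C@H]4[C@@H]5CC[C@@H]5[C@H]4[C@@H]3C[C@@H]2O1 | intermediate
13 | cyclic sulfate of 11 | O=S1(=O)O[C@H]2C[C@@H]3[C@H]4[C@@H]5CC[C@@H]5[C@H]4[C@@H]3C[C@@H]2O1 | intermediate
14 | lithium ladderan-a1-yl sulfate | [Li+].[O-]S(=O)(=O)O[C@H]1C[C@@H]2[C@H]3[C@@H]4CC[C@@H]4[C@H]3[C@@H]2CC1 | intermediate
15 | ladderan-a1-ol, hydroxyl on the convex face | O[C@H]1C[C@@H]2[C@H]3[C@@H]4CC[C@@H]4[C@H]3[C@@H]2CC1 | intermediate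
16 | ladderan-a1-one | O=C1C[C@@H]2[C@H]3[C@@H]4CC[C@@H]4[C@H]3[C@@H]2CC1 | intermediate
17 | potassium a1(a2)-enolate of 16 | [K+].[O-]C=1C[C@@H]2[C@H]3[C@@H]4CC[C@@H]4[C@H]3[C@@H]2CC=1 | intermediate
18 | a1-enol triflate, a1=a2 double bond | FC(F)(F)S(=O)(=O)OC=1C[C@@H]2[C@H]3[C@@H]4CC[C@@H]4[C@H]3[C@@H]2CC=1 | intermediate
19 | 8-bromooct-1-ene | C=CCCCCCCBr | starting material
20 | 2,2-dimethyl-1,3-dioxan-5-ol | CC1(C)OCC(O)CO1 | starting material
21 | sodium 2,2-dimethyl-1,3-dioxan-5-olate | [Na+].[O-]C1COC(C)(C)OC1 | intermediate
22 | 2,2-dimethyl-5-(oct-7-en-1-yloxy)-1,3-dioxane | C=CCCCCCCOC1COC(C)(C)OC1 | intermediate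
23 | 9-{8-[(2,2-dimethyl-1,3-dioxan-5-yl)oxy]octyl}-9-borabicyclo[3.3.1]nonane | CC1(C)OCC(CO1)OCCCCCCCCB2C3CCCC2CCC3 | intermediate
24 | 5-{[8-(ladder-a1-en-a1-yl)octyl]oxy}-2,2-dimethyl-1,3-dioxane | CC1(C)OCC(CO1)OCCCCCCCCC=5C[C@@H]2[C@H]3[C@@H]4CC[C@@H]4[C@H]3[C@@H]2CC=5 | intermediate
25 | 5-{[8-(ladderan-a1-yl)octyl]oxy}-2,2-dimethyl-1,3-dioxane, chain cis to ring B | CC1(C)OCC(CO1)OCCCCCCCC[C@@H]5C[C@@H]2[C@H]3[C@@H]4CC[C@@H]4[C@H]3[C@@H]2CC5 | intermediate
26 | 2-O-[8-(ladderan-a1-yl)octyl]glycerol, CNP0193334.1 | OCC(CO)OCCCCCCCC[C@H]1CC[C@@H]2[C@H](C1)[C@H]1[C@@H]3CC[C@@H]3[C@@H]21 | target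

**Step count and risks**

Total: 15 steps. Longest linear sequence: 13 steps (steps 1, 3–11, 13–15).

Step 3 (highest risk). The strongly reducing dianion may transfer single electrons to the C–Br bonds, after which the β-acetal oxygen can be expelled reductively. The second alkylation may also occur between molecules and give oligomers. The fallback replaces the dihalide by a sulfate ester, which is not reduced by electron transfer and carries no halide. It sets out from 5 and comes back at 7. Commercial 2,3-O-isopropylidene-L-threitol F1 is converted with SOCl2/Et3N into the seven-membered cyclic sulfite F2 and oxidised (RuCl3 cat., NaIO4) to the 1,4-cyclic sulfate F3. Addition of F3 to 5 at −78 °C should open the sulfate ring by SN2 at one primary carbon and give the sulfate-tethered dipotassium cyclooctatrienide F4. On warming, the flanking ring carbon displaces the sulfate monoester in the same 6-exo-tet sense, as carbanions and phosphides do with cyclic sulfates. The C2 symmetry argument is unchanged and 7 results.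

Step 5. Light may instead drive ring opening of the cyclohexadiene or its cycloreversion with loss of benzene, and any residual triene 7 would be photolysed along other channels. The fallback builds rings C and D by cycloaddition, not electrocyclisation. It sets out from 7 (through its tautomer 8) and comes back at 10, so it also makes the position of the step 4 equilibrium irrelevant. Triene 7 is heated with dimethyl acetylenedicarboxylate (PhMe, 80 °C). The Diels–Alder reaction drains the equilibrium through 8, adding anti to ring B, to give the bicyclo[2.2.2]octadiene Diels–Alder adduct F5. Short-path thermolysis at about 200 °C under reduced pressure effects the retro-Diels–Alder loss of dimethyl phthalate and releases the ring-A-fused cyclobutene F6, in which ring B is a cyclobutene. Copper-triflate-catalysed [2+2] photocycloaddition [(CuOTf)2·C6H6, hν 254 nm, Et2O] of F6 with excess cyclobutene should then add to the exo face with the usual cis-anti-cis outcome and give 10 directly.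

Step 9. Hydride may attack at sulfur (returning diol 11) or act as a base, so that the sulfate is lost without a C–H bond being formed at the unactivated secondary carbon. The fallback separates C–O cleavage from C–H formation. It sets out from 13 and comes back at 15. PhSeNa [from (PhSe)2 and NaBH4, EtOH/THF], a soft and weakly basic nucleophile, should open 13 at a2 under the same conformational bias to give the sodium alkyl sulfate F7. Mild acid hydrolysis then gives the cis-hydroxy selenide F8. Homolytic C–Se cleavage with Bu3SnH and Et3B/air at room temperature replaces selenium by hydrogen and returns 15. As in step 9, the alcohol from opening at a1 is a diastereomer and is removed at this stage.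

Further compounds
F1 | step 3 | 2,3-O-isopropylidene-L-threitol | OC[C@@H]1OC(C)(C)O[C@H]1CO
F2 | step 3 | 2,3-O-isopropylidene-L-threitol 1,4-cyclic sulfite | O=S1OC[C@@H]2OC(C)(C)O[C@H]2CO1
F3 | step 3 | 2,3-O-isopropylidene-L-threitol 1,4-cyclic sulfate | O=S1(=O)OC[C@@H]2OC(C)(C)O[C@H]2CO1
F4 | step 3 | dipotassium salt of the cyclooctatrienide carrying the (sulfonatooxymethyl)dioxolanylmethyl tether | [K+].[K+].[O-]S(=O)(=O)OC[C@@H]1OC(C)(C)O[C@H]1CC2C=CC=CC=C[CH-]2
F5 | step 5 | Diels–Alder adduct of 8 with dimethyl acetylenedicarboxylate (dienophile anti to ring B) | CC1(C)O[C@H]2C[C@@H]3[C@H]4[C@H]5C=C[C@H](C(C(=O)OC)=C5C(=O)OC)[C@H]4[C@@H]3C[C@@H]2O1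
F6 | step 5 | cis-bicyclo[4.2.0]oct-7-ene-3,4-trans-diol acetonide (ring A fused to a cyclobutene) | CC1(C)O[C@H]2C[C@@H]3C=C[C@@H]3C[C@@H]2O1
F7 | step 9 | sodium a2-(phenylselanyl)ladderan-a1-yl sulfate | [Na+].[O-]S(=O)(=O)O[C@H]1C[C@@H]2[C@H]3[C@@H]4CC[C@@H]4[C@H]3[C@@H]2C[C@H]1[Se]c5ccccc5
F8 | step 9 | a2-(phenylselanyl)ladderan-a1-ol (hydroxyl and selenium cis) | O[C@H]1C[C@@H]2[C@H]3[C@@H]4CC[C@@H]4[C@H]3[C@@H]2C[C@H]1[Se]c5ccccc5
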